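The readings are calculated for an exercise.

I began with the easy step, the bookkeeping: every mole of starting material ends in target or in side product.

| flask | starting material | catalyst | temperature | remark | time |
|---|---|---|---|---|---|
| birch | 0.30 M | 0.30 mM | 5 °C | the very flask that is asked about, followed so far |  |
| alder | 0.20 M | 0.30 mM | 11 °C | run made earlier |  |
| flask | 0.30 M | 0.30 mM | 5 °C |  | 30 h |

birch run (percent of the starting material charged)

| time / h | target / % | starting material / % |
|---|---|---|
| 2.50 | 66.4 | 1.3 |
| 6.00 | 65.3 | 0 |
| 12.0 | 67.6 | 1.0 |
| 20.0 | 68.6 | 0 |

alder run (percent of the starting material charged)

| time / min | target / % | starting material / % |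
|---|---|---|
| 8.00 | 64.1 | 18.5 |
| 20.0 | 71.0 | 1.4 |
| 40.0 | 74.4 | 0 |
| 60.0 | 73.8 | 0 |

(each reading ± 1 percentage point)

- noon: at 30 h take out 90% of the target then present, then wait 2.5 d
- summer: change nothing and wait 2.5 d more
- dusk: at 30 h add catalyst, 100% of the amount charged, then wait 2.5 d
- autumn: at 30 h raise the temperature by 20 K, then wait 2.5 d

- target, in percent of the starting material first charged, at 30 h
- the option that brings most further target ("none" if no option brings more than 2 percentage points) (noon / summer / dusk / autumn / none)
- target present, with what was taken out counted in, in percent of the starting material first charged, after summer
- target present, with what was taken out counted in, in percent of the starting material first charged, after autumn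

- percentages count the starting material that a species holds: one side product counts as two
- target taken out counts as made
- steps thought possible: starting material + catalyst -> catalyst + target; starting material + target -> side product
- additions bring no volume worth counting

I kept the ledger on birch, the flask asked about. Starting material is the limiting reagent, and birch read 0% of it at 20.0 h, less than the scatter of 1 percentage point. Its four target readings averaged 67.0%, with a standard error of 0.5 points. One side product holds two shares, one of them target already made, so I closed the books thus:

target kept: 67.0%
side product: 33.0%
starting material through the first step: 83.5%
starting material through the second step: 16.5%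

Each step takes one starting material. If both are first order in it, c(starting material) cancels from their ratio, and c(target) sets the split, held against the catalyst:

second step / first step = c(target) / c_tie

I took the mean c(target) as its final value divided by 2, which gave:

c_tie = 0.508 M

This tie concentration, the c(target) at which both steps run equally fast, is a reading, and it holds for this catalyst and temperature. For a yield Y, the rule is:

(1 − Y) / (1 + Y) = Y c(starting material) / (2 c_tie)

Time does not enter the rule. Both steps need starting material, so I booked 67.0% at 30 h, after summer and after autumn, and no option passing 2 points.

The forecast gave 67.1% (66.2% to 68%), 67.1% after summer, 67.1% after autumn and none as best, since “once it is used up nothing can change”.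

The flask gave 67.0%, 67.0% after summer, 67.0% after autumn, and none as best.

    starting material + catalyst → catalyst + target (k = 6.67 M⁻¹ s⁻¹, Ea = 48.0 kJ mol⁻¹)
    starting material + target → side product (k = 0.00365 M⁻¹ s⁻¹, Ea = 57.0 kJ mol⁻¹)
    (constants at 5 °C)

With c_tie, the closing c(target) in this flask stood at 0.396 of the tie. For the neighbour with 0.75 M starting material, I set 0.738 as the factor on Y in the rule, which gave 47.8% against a simulated 46.2%. Reading at 30 h rather than later made no difference. At ten times the time, after 300 h, the flask held 0% starting material, 33.0% side product and 67.0% target.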